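At this reading the dusk, summer, spring and midnight runs are in and the winter run is still shut; the question is what its small catalyst charge gives by 30 min.

| flask | starting material | coupling partner | catalyst | time |
|---|---|---|---|---|
| dusk | 0.0800 M | 0.240 M | 0.00800 M |  |
| summer | 0.0480 M | 0.208 M | 0.00800 M |  |
| spring | 0.160 M | 0.240 M | 0.00800 M |  |
| midnight | 0.0800 M | 0.240 M | 0.00400 M |  |
| winter | 0.0800 M | 0.240 M | 0.00230 M | 30 min |

- dusk run (time / min: [target] / M): 1.1: 0.0055; 3.3: 0.0180; 6.2: 0.0329; 9.9: 0.0479; 14: 0.0566; 19: 0.0660; 24: 0.0711; 30: 0.0733
- summer run (time / min: [target] / M): 1.1: 0.0036; 3.3: 0.0115; 6.2: 0.0208; 9.9: 0.0281; 14: 0.0353; 19: 0.0406; 24: 0.0444; 30: 0.0457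
- spring run (time / min: [target] / M): 1.1: 0.0136; 3.3: 0.0387; 6.2: 0.0672; 9.9: 0.0985; 14: 0.1208; 19: 0.1400; 24: 0.1502; 30: 0.1557
- midnight run (time / min: [target] / M): 1.1: 0.0027; 3.3: 0.0113; 6.2: 0.0221; 9.9: 0.0331; 14: 0.0423; 19: 0.0514; 24: 0.0581; 30: 0.0661

(each reading ± 8 × 10⁻⁴ M)

1. the power of [catalyst] that the first rate follows, about the charge of the dusk run; measure it at two percent of starting material made into target
2. the power of [coupling partner] that the first rate follows, about the charge of the dusk run; measure it at two percent of starting material made into target
3. the summer run starts with 0.0320 M less of starting material and of coupling partner than the dusk run, and with no target. Compared where both hold the same amount of starting material, once fifteen percent of what the summer run was charged with has turned into target, is the summer run faster, slower or alike (within a tenth)?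
4. target in the winter run at 30 min, as a share of the starting material charged

- Overall: starting material + coupling partner -> target, with catalyst as catalyst.
- Constant volume, constant temperature.
- What is held in complexes is read along with the free species.
- An order is taken over about fifteen percent of the charge, up and down.

Both sides start from the same reading. Call τ the time at which target reaches half of the starting material charged. The spring run holds twice the starting material of the dusk run, yet at 9.9 min it has turned 61.6% of its charge into target against 59.9% in the dusk run, so a run can be read as a pseudo-first-order decay. Integrating rate = k·c(starting material) gives target over charge = 1 − exp(−k t), with k = ln(2)/τ. Read at a single clock t, the same curve gives k = −ln(1 − share)/t. At 14 min the dusk run holds 0.0566 M of target and so reads 0.0878 /min, and the midnight run, with 0.0423 M at that clock, reads 0.0537 /min at half the catalyst; both are readings and carry the scatter.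

The dispute is over what lies between these two constants and the winter charge of 0.00230 M. The power side sets k proportional to a power of c(catalyst). Its exponent from the two runs is 0.708, which carries the winter run to 0.0363 /min and a share of 66.3%.

The line side, whose reckoning is the one committed to here, sets k = background + slope·c(catalyst), two parallel channels. Its slope is 8.52 /M/min and its intercept is 0.0197 /min. This intercept is the background constant, the part of k on the line through the dusk and midnight constants that carries no catalyst.

The power side objects that no run shows a flask without catalyst. The line side replies that the exponent rests on the same two constants. Both curves pass through both points, so they part where the winter charge lies lower than the midnight charge. There the line's 0.0393 /min is higher than the power side's constant, and its share is 69.2%.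

The forecast stands with the power side: 0.7 for catalyst, −0.5 for coupling partner, alike for the summer comparison, and 66% for the winter run. Its ground for the catalyst is this: “Halving catalyst gives k about 0.055 versus 0.09, a ratio near 0.6, so the order is about 0.7.”

    catalyst + starting material → catalyst-substrate complex (70.80 /M/min)
    catalyst-substrate complex + coupling partner → target + catalyst (30.00 /M/min)
    starting material + coupling partner ⇌ idle substrate-reagent adduct, settled at all times (38.30 /M)
    starting material + coupling partner → target (0.8700 /M/min)

The winter run gives 69.7%, closer to the line's share than to the forecast; the powers are 0.63 for catalyst and −0.32 for coupling partner, and the summer run is alike. At the dusk charge the power side keeps its ground: the catalyst power of 0.63 lies nearer the forecast's 0.7 than the line's local 0.776. The conversion of starting material + coupling partner into target moves the readings by 10 units of scatter, root mean square. The winter constant comes to 0.0398 /min, of which the background is half. For the summer run, which entered neither constant, the line gives τ = 7.89 min against 7.69 min read.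

All runs were generated by integration for an exercise; the scatter is artificial.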